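**Plan**
1. Cuts: the target is the trans (2S,3R)-2-aryl-3-hydroxymethyl-7-methoxy-2,3-dihydrobenzofuran with a methyl propanoate chain at C5. Bonds C3a–C7a and C6–C7 are cut together, which opens benzene ring A and the dihydrofuran ring to a 2,4-disubstituted furan and an ethynyl ether on O1. Next come O1–C(alkyne), C2–C3 (aldol) and furan C4–CH2 (cross-coupling).
2. Enabling feature: ring A carries oxygen on the neighbouring carbons C7a (O1) and C7 (OMe), C7a adjoins the fusion carbon C3a, and O1 is tied back to C3a through C2 and C3. Hence C3a, C4, C5 and C6 map onto furan C2 to C5 (chain on furan C4), C7a and C7 onto O–C≡CH, and the C7 oxygen onto the furan oxygen.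
3. Forward order: the side chain is joined to the bromofuran, the formyl group is homologated to the acetic acid, and the aldol attaches the syringyl unit. The ethynyl ether is then installed, one gold-catalysed isomerisation closes both rings (ring A arises last), and the chain terminus is finally raised to the methyl ester.
4. Stereochemistry: both centres come from one syn aldol controlled by (S)-4-benzyl-2-oxazolidinone. No bond at either centre is broken afterwards, so syn in the chain becomes trans in the ring.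

Key step: step 12

Remark: the labels O1, C2, C3, C3a, C4–C7 and C7a are those of the dihydrobenzofuran core and are also used for the corresponding atoms of the precursors. The descriptors of the target SMILES read (2S,3R), trans.

**Step 1**
Reactants: 1 allyl alcohol
Product: 2 allyloxy(triisopropyl)silane
Conditions: TIPSCl, imidazole, CH2Cl2, 0 °C → rt
Reagents that add atoms: chlorotriisopropylsilane, CC(C)[Si](Cl)(C(C)C)C(C)C
Why: Imidazole-promoted silylation of a primary alcohol; the bulky silyl ether should outlast boranes, strong bases, hydride and the gold salt and is orthogonal to the benzyl ethers used later.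

**Step 2**
Reactants: 2 allyloxy(triisopropyl)silane; 3 4-bromo-2-furaldehyde
Product: 5 4-[3-(triisopropylsilyloxy)propyl]furan-2-carbaldehyde, via alkylborane 4 (not isolated)
Conditions: 9-BBN-H (slight deficit relative to 2), THF, 0 °C → rt; then 3, PdCl2(dppf) (5 mol %), aq. K3PO4, DMF, 50 °C
Reagents that add atoms: none
Why: Anti-Markovnikov hydroboration puts boron on the terminal carbon and the B-alkyl Suzuki–Miyaura coupling joins this carbon to furan C4, the formyl group easing oxidative addition and surviving because no B–H is left when 3 is added.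

**Step 3**
Reactants: 5 4-[3-(triisopropylsilyloxy)propyl]furan-2-carbaldehyde
Product: 6 2-vinyl-4-[3-(triisopropylsilyloxy)propyl]furan
Conditions: MePPh3Br, KOtBu, THF, 0 °C
Reagents that add atoms: methyltriphenylphosphonium bromide, C[P+](c1ccccc1)(c1ccccc1)c1ccccc1.[Br-]
Why: Wittig methylenation of a non-enolisable heteroaromatic aldehyde with the unstabilised ylide is fast at low temperature and touches neither the furan nor the silyl ether.

**Step 4**
Reactants: 6 2-vinyl-4-[3-(triisopropylsilyloxy)propyl]furan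
Product: 8 2-{4-[3-(triisopropylsilyloxy)propyl]furan-2-yl}ethanol, via furylethylborane 7 (not isolated)
Conditions: 9-BBN-H, THF, 0 °C → rt; then aq. NaOH, H2O2, 0 °C
Reagents that add atoms: hydrogen peroxide, OO
Why: Hydroboration–oxidation, in which the bulky borane adds to the vinyl group with boron on the terminal carbon, leaves the aromatic furan alone and is replaced by hydroxyl with alkaline peroxide.

**Step 5**
Reactants: 8 2-{4-[3-(triisopropylsilyloxy)propyl]furan-2-yl}ethanol
Product: 10 {4-[3-(triisopropylsilyloxy)propyl]furan-2-yl}acetic acid, via furylacetaldehyde 9 (not isolated)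
Conditions: TEMPO (cat.), PhI(OAc)2 (2.2 equiv), aq. MeCN, 0 °C → rt
Reagents that add atoms: water, O
Why: The oxoammonium (TEMPO) oxidation with PhI(OAc)2 as terminal oxidant takes the primary alcohol through aldehyde 9 and its hydrate to the acid under metal-free, nearly neutral conditions that a dialkylfuran and a silyl ether should tolerate.

**Step 6**
Reactants: 10 {4-[3-(triisopropylsilyloxy)propyl]furan-2-yl}acetic acid; 11 (S)-4-benzyl-2-oxazolidinone
Product: 13 (S)-4-benzyl-3-({4-[3-(triisopropylsilyloxy)propyl]furan-2-yl}acetyl)oxazolidin-2-one, via mixed pivalic anhydride 12 (not isolated)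
Conditions: PivCl, Et3N, THF, −20 °C; then LiCl, 11, −20 °C → rt
Reagents that add atoms: none
Why: N-Acylation of the oxazolidinone through the mixed pivalic anhydride under LiCl/Et3N activation needs no strong base, which suits an acid whose alpha protons are activated by the furan.

**Step 7**
Reactants: 14 syringaldehyde
Product: 15 4-benzyloxy-3,5-dimethoxybenzaldehyde
Conditions: BnBr, K2CO3, DMF, rt
Reagents that add atoms: benzyl bromide, BrCc1ccccc1
Why: Williamson ether synthesis on the phenoxide; benzyl withstands all later steps and leaves by hydrogenolysis together with the second benzyl ether.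

**Step 8**
Reactants: 13 (S)-4-benzyl-3-({4-[3-(triisopropylsilyloxy)propyl]furan-2-yl}acetyl)oxazolidin-2-one; 15 4-benzyloxy-3,5-dimethoxybenzaldehyde
Product: 18 syn aldol adduct (4S)-4-benzyl-3-[(2R,3S)-3-(4-benzyloxy-3,5-dimethoxyphenyl)-3-hydroxy-2-{4-[3-(triisopropylsilyloxy)propyl]furan-2-yl}propanoyl]oxazolidin-2-one, via Z-boron enolate 16 (not isolated), via boron aldolate 17 (not isolated)
Conditions: Bu2BOTf, Et3N, CH2Cl2, −78 → 0 °C; 15, −78 → 0 °C; then pH 7 buffer, MeOH, H2O2, 0 °C
Reagents that add atoms: none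
Why: Evans syn aldol, in which soft enolisation gives Z enolate 16 that reacts through a Zimmerman–Traxler chair on the face away from the benzyl group of the (S)-auxiliary, so both centres (future C3 and future C2) are set at once in the syn relation before buffered peroxide cleaves aldolate 17.

**Step 9**
Reactants: 18 syn aldol adduct
Product: 19 (1S,2R)-1-(4-benzyloxy-3,5-dimethoxyphenyl)-2-{4-[3-(triisopropylsilyloxy)propyl]furan-2-yl}propane-1,3-diol
Conditions: LiBH4, MeOH (1 equiv), THF, 0 °C
Reagents that add atoms: none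
Why: Reductive removal of the auxiliary by LiBH4 turns the imide carbonyl into the primary alcohol at a temperature where retro-aldol cleavage and epimerisation of the furyl-bearing centre should not compete, and it returns 11.

**Step 10**
Reactants: 19 (1S,2R)-diol
Product: 20 (1S,2R)-3-benzyloxy-1-(4-benzyloxy-3,5-dimethoxyphenyl)-2-{4-[3-(triisopropylsilyloxy)propyl]furan-2-yl}propan-1-ol
Conditions: Ag2O, BnBr (1.1 equiv), CH2Cl2, rt, dark
Reagents that add atoms: benzyl bromide, BrCc1ccccc1
Why: The Ag2O-mediated Williamson monoalkylation of a 1,3-diol favours the unhindered primary hydroxyl over the flanked secondary benzylic one under non-basic conditions and leaves free exactly the hydroxyl that will become O1.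

**Step 11**
Reactants: 20 (1S,2R)-3-benzyloxy-1-aryl-2-furylpropan-1-ol
Product: 23 ethynyl ether (1S,2R)-3-benzyloxy-1-(4-benzyloxy-3,5-dimethoxyphenyl)-1-ethynyloxy-2-{4-[3-(triisopropylsilyloxy)propyl]furan-2-yl}propane, via dichlorovinyl ether 21 (not isolated), via lithium acetylide 22 (not isolated)
Conditions: KH, THF, 0 °C; Cl2C=CHCl, −50 °C → rt; then n-BuLi (2.2 equiv), −78 → −40 °C; MeOH, −78 °C; quick filtration through Et3N-deactivated silica, used at once
Reagents that add atoms: trichloroethylene, ClC=C(Cl)Cl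
Why: This is the trichloroethylene route to ynol ethers, in which 20 deprotonated by KH adds to dichloroacetylene released in the flask to give (E)-ether 21 and n-BuLi then effects dehydrochlorination and chlorine–lithium exchange to 22, which is protonated; the C–O bond at the stereocentre is never broken and any lithiation at furan C5 is undone by the same quench.

**Step 12**
Reactants: 23 ethynyl ether
Product: 26 (2S,3R)-2-(4-benzyloxy-3,5-dimethoxyphenyl)-3-(benzyloxymethyl)-5-[3-(triisopropylsilyloxy)propyl]-2,3-dihydrobenzofuran-7-ol, via oxepine 24 (not isolated), via arene oxide 25 (not isolated)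
Conditions: AuCl3 (5 mol %), dry MeCN (0.01 M), 4 Å MS, 0 °C → rt
Reagents that add atoms: none
Why: AuCl3 (trivalent gold) binds the alkyne of 23, which the ether oxygen polarises so that the oxygen-bearing carbon is electrophilic; furan C2 attacks it (bond C3a–C7a), back-donation from the vinylgold gives a cyclopropyl gold carbene at the former terminal carbon, the furan C2–O bond breaks to a gold-carbene dienal, and the aldehyde oxygen adds to the carbene carbon with release of the catalyst to give oxepine 24, which closes to arene oxide 25 (bond C6–C7) and opens to phenol 26. The closest known reaction type is the gold-catalysed furan-yne phenol synthesis, which is documented for furans joined to alkynyl ethers through a three-atom C–C–O tether and then gives 7-hydroxy-2,3-dihydrobenzofurans. The dihydrofuran ring closes 5-exo-dig at the alkyne (5-exo-trig as seen from the furan C2=C3 bond), and ring A closes by the disrotatory six-electron electrocyclisation of the oxepine. No lasting stereocentre is created: C2 and C3 lie on the tether, none of their bonds is touched, and the syn arrangement of 23 becomes the trans (2S,3R) arrangement of 26. The furan must outrun both the dimethoxyaryl ring and ionisation of the benzylic C2–O bond; the arene could reach the electrophilic carbon only through a ring containing its own ipso–ortho bond (5-endo-trig) or would have to attack the electronically mismatched terminal carbon, and ionisation is slowed because both methoxy groups stand meta to C2 and twist the 4-benzyloxy group out of conjugation. The hydroxyl ends at C7 because cleavage of the C6–O bond of 25 leaves a cation delocalised onto C7a and stabilised there by O1, whereas cleavage of C7–O has no such help.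

**Step 13**
Reactants: 26 7-hydroxy-2,3-dihydrobenzofuran
Product: 27 (2S,3R)-2-(4-benzyloxy-3,5-dimethoxyphenyl)-3-(benzyloxymethyl)-7-methoxy-5-[3-(triisopropylsilyloxy)propyl]-2,3-dihydrobenzofuran
Conditions: MeI, K2CO3, DMF, rt
Reagents that add atoms: iodomethane, CI
Why: Williamson methylation of the only acidic hydroxyl installs the C7 methoxy group.

**Step 14**
Reactants: 27 7-methoxy silyl ether
Product: 28 3-[(2S,3R)-2-(4-benzyloxy-3,5-dimethoxyphenyl)-3-(benzyloxymethyl)-7-methoxy-2,3-dihydrobenzofuran-5-yl]propan-1-ol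
Conditions: TBAF, THF, 0 °C → rt
Reagents that add atoms: none
Why: Fluoride-induced cleavage of the Si–O bond frees the chain alcohol while benzyl and methyl ethers are inert.

**Step 15**
Reactants: 28 primary alcohol
Product: 30 3-[(2S,3R)-2-(4-benzyloxy-3,5-dimethoxyphenyl)-3-(benzyloxymethyl)-7-methoxy-2,3-dihydrobenzofuran-5-yl]propanoic acid, via aldehyde 29 (not isolated)
Conditions: TEMPO (cat.), PhI(OAc)2 (2.2 equiv), aq. MeCN, rt
Reagents that add atoms: water, O
Why: The TEMPO/PhI(OAc)2 oxidation acts on the single free alcohol and, with no free phenol present, should spare the fully etherified electron-rich arenes.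

**Step 16**
Reactants: 30 carboxylic acid
Product: 31 methyl 3-[(2S,3R)-2-(4-benzyloxy-3,5-dimethoxyphenyl)-3-(benzyloxymethyl)-7-methoxy-2,3-dihydrobenzofuran-5-yl]propanoate
Conditions: MeI, K2CO3, DMF, rt
Reagents that add atoms: iodomethane, CI
Why: O-Alkylation of the carboxylate (SN2) gives the methyl ester without acid and so without risk to the benzylic C2–O1 bond.

**Step 17**
Reactants: 31 dibenzyl methyl ester
Product: 32 methyl 3-[(2S,3R)-2-(4-hydroxy-3,5-dimethoxyphenyl)-3-(hydroxymethyl)-7-methoxy-2,3-dihydrobenzofuran-5-yl]propanoate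
Conditions: H2 (1 atm), Pd/C, EtOAc/MeOH, rt
Reagents that add atoms: none
Why: Catalytic hydrogenolysis cleaves both O-benzyl bonds, while the cyclic secondary C2–O1 bond reacts much more slowly, so the reaction is stopped once two equivalents of hydrogen are taken up.

**Compound list**
1 | allyl alcohol | C=CCO | starting material
2 | allyloxy(triisopropyl)silane | C=CCO[Si](C(C)C)(C(C)C)C(C)C | intermediate
3 | 4-bromo-2-furaldehyde | O=Cc1cc(Br)co1 | starting material
4 | B-[3-(triisopropylsilyloxy)propyl]-9-borabicyclo[3.3.1]nonane (not isolated) | CC(C)[Si](C(C)C)(C(C)C)OCCCB1C2CCCC1CCC2 | intermediate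
5 | 4-[3-(triisopropylsilyloxy)propyl]furan-2-carbaldehyde | CC(C)[Si](C(C)C)(C(C)C)OCCCc1coc(C=O)c1 | intermediate
6 | 2-vinyl-4-[3-(triisopropylsilyloxy)propyl]furan | CC(C)[Si](C(C)C)(C(C)C)OCCCc1coc(C=C)c1 | intermediate
7 | B-(2-{4-[3-(triisopropylsilyloxy)propyl]furan-2-yl}ethyl)-9-borabicyclo[3.3.1]nonane (not isolated) | CC(C)[Si](C(C)C)(C(C)C)OCCCc1coc(CCB2C3CCCC2CCC3)c1 | intermediate
8 | 2-{4-[3-(triisopropylsilyloxy)propyl]furan-2-yl}ethanol | CC(C)[Si](C(C)C)(C(C)C)OCCCc1coc(CCO)c1 | intermediate
9 | {4-[3-(triisopropylsilyloxy)propyl]furan-2-yl}acetaldehyde (not isolated) | CC(C)[Si](C(C)C)(C(C)C)OCCCc1coc(CC=O)c1 | intermediate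
10 | {4-[3-(triisopropylsilyloxy)propyl]furan-2-yl}acetic acid | CC(C)[Si](C(C)C)(C(C)C)OCCCc1coc(CC(=O)O)c1 | intermediate
11 | (S)-4-benzyl-2-oxazolidinone | O=C1N[C@@H](Cc2ccccc2)CO1 | starting material
12 | mixed pivalic anhydride of 10 (not isolated) | CC(C)[Si](C(C)C)(C(C)C)OCCCc1coc(CC(=O)OC(=O)C(C)(C)C)c1 | intermediate
13 | (S)-4-benzyl-3-({4-[3-(triisopropylsilyloxy)propyl]furan-2-yl}acetyl)oxazolidin-2-one | CC(C)[Si](C(C)C)(C(C)C)OCCCc1coc(CC(=O)N2[C@@H](Cc3ccccc3)COC2=O)c1 | intermediate
14 | syringaldehyde | COc1cc(C=O)cc(OC)c1O | starting material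
15 | 4-benzyloxy-3,5-dimethoxybenzaldehyde | COc1cc(C=O)cc(OC)c1OCc1ccccc1 | intermediate
16 | (Z)-dibutylboron enolate of 13 (not isolated) | CC(C)[Si](C(C)C)(C(C)C)OCCCc1coc(/C=C(\OB(CCCC)CCCC)N2[C@@H](Cc3ccccc3)COC2=O)c1 | intermediate
17 | dibutylboron aldolate of 18 (not isolated) | CC(C)[Si](C(C)C)(C(C)C)OCCCc1coc(c1)[C@H](C(=O)N1[C@@H](Cc2ccccc2)COC1=O)[C@@H](c1cc(OC)c(OCc2ccccc2)c(OC)c1)OB(CCCC)CCCC | intermediate
18 | syn aldol adduct, (4S) auxiliary, (2R,3S) acyl chain | CC(C)[Si](C(C)C)(C(C)C)OCCCc1coc(c1)[C@H](C(=O)N1[C@@H](Cc2ccccc2)COC1=O)[C@@H](c1cc(OC)c(OCc2ccccc2)c(OC)c1)O | intermediate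
19 | (1S,2R)-1-(4-benzyloxy-3,5-dimethoxyphenyl)-2-{4-[3-(triisopropylsilyloxy)propyl]furan-2-yl}propane-1,3-diol | CC(C)[Si](C(C)C)(C(C)C)OCCCc1coc(c1)[C@H](CO)[C@@H](c1cc(OC)c(OCc2ccccc2)c(OC)c1)O | intermediate
20 | (1S,2R)-3-benzyloxy-1-(4-benzyloxy-3,5-dimethoxyphenyl)-2-{4-[3-(triisopropylsilyloxy)propyl]furan-2-yl}propan-1-ol | CC(C)[Si](C(C)C)(C(C)C)OCCCc1coc(c1)[C@H](COCc1ccccc1)[C@@H](c1cc(OC)c(OCc2ccccc2)c(OC)c1)O | intermediate
21 | (E)-1,2-dichlorovinyl ether of 20 (not isolated) | CC(C)[Si](C(C)C)(C(C)C)OCCCc1coc(c1)[C@H](COCc1ccccc1)[C@@H](c1cc(OC)c(OCc2ccccc2)c(OC)c1)O/C(Cl)=C\Cl | intermediate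
22 | lithium acetylide of 23 (not isolated) | CC(C)[Si](C(C)C)(C(C)C)OCCCc1coc(c1)[C@H](COCc1ccccc1)[C@@H](c1cc(OC)c(OCc2ccccc2)c(OC)c1)OC#C[Li] | intermediate
23 | ethynyl ether of 20, (1S,2R) | CC(C)[Si](C(C)C)(C(C)C)OCCCc1coc(c1)[C@H](COCc1ccccc1)[C@@H](c1cc(OC)c(OCc2ccccc2)c(OC)c1)OC#C | intermediate
24 | oxepine (former furan oxygen between C6 and C7; C7=C7a, C3a=C4, C5=C6; tether centres unchanged; not isolated) | CC(C)[Si](C(C)C)(C(C)C)OCCCC1=COC=C2O[C@H](c3cc(OC)c(OCc4ccccc4)c(OC)c3)[C@@H](COCc3ccccc3)C2=C1 | intermediate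
25 | arene oxide (6,7-epoxide; C3a=C7a, C4=C5; epoxide face not defined; not isolated) | CC(C)[Si](C(C)C)(C(C)C)OCCCC1=CC2=C(O[C@H](c3cc(OC)c(OCc4ccccc4)c(OC)c3)[C@H]2COCc3ccccc3)C4OC14 | intermediate
26 | (2S,3R)-2-(4-benzyloxy-3,5-dimethoxyphenyl)-3-(benzyloxymethyl)-5-[3-(triisopropylsilyloxy)propyl]-2,3-dihydrobenzofuran-7-ol | CC(C)[Si](C(C)C)(C(C)C)OCCCc1cc(O)c2c(c1)[C@H](COCc1ccccc1)[C@@H](c1cc(OC)c(OCc3ccccc3)c(OC)c1)O2 | intermediate
27 | 7-methyl ether of 26, (2S,3R) | CC(C)[Si](C(C)C)(C(C)C)OCCCc1cc(OC)c2c(c1)[C@H](COCc1ccccc1)[C@@H](c1cc(OC)c(OCc3ccccc3)c(OC)c1)O2 | intermediate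
28 | 3-[(2S,3R)-2-(4-benzyloxy-3,5-dimethoxyphenyl)-3-(benzyloxymethyl)-7-methoxy-2,3-dihydrobenzofuran-5-yl]propan-1-ol | OCCCc1cc(OC)c2c(c1)[C@H](COCc1ccccc1)[C@@H](c1cc(OC)c(OCc3ccccc3)c(OC)c1)O2 | intermediate
29 | corresponding propanal (not isolated) | O=CCCc1cc(OC)c2c(c1)[C@H](COCc1ccccc1)[C@@H](c1cc(OC)c(OCc3ccccc3)c(OC)c1)O2 | intermediate
30 | corresponding propanoic acid | OC(=O)CCc1cc(OC)c2c(c1)[C@H](COCc1ccccc1)[C@@H](c1cc(OC)c(OCc3ccccc3)c(OC)c1)O2 | intermediate
31 | methyl ester of 30 | COC(=O)CCc1cc(OC)c2c(c1)[C@H](COCc1ccccc1)[C@@H](c1cc(OC)c(OCc3ccccc3)c(OC)c1)O2 | intermediate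
32 | methyl 3-[(2S,3R)-2-(4-hydroxy-3,5-dimethoxyphenyl)-3-(hydroxymethyl)-7-methoxy-2,3-dihydrobenzofuran-5-yl]propanoate | COC(=O)CCc1cc(OC)c2c(c1)[C@H](CO)[C@@H](c1cc(OC)c(O)c(OC)c1)O2 | target

**Step count**
Total steps: 17. Longest linear sequence: 16 (steps 1–6 and 8–17; step 7 is the side branch).

**Steps most likely to fail**

*Step 12.* Four processes may interfere before the intramolecular 5-exo attack takes place or before turnover is complete.
- The gold-activated ynol ether may lose the benzylic carbon by heterolysis.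
- It may be hydrated by traces of water.
- It may be attacked by the free C5 of a second furan molecule.
- The catalyst may be reduced by the electron-rich product, which would stop turnover.

The fallback buys ring A instead of building it and closes only O1–C2. It sets out from alkylborane 4, with 11 and 15 as partners, and returns at 27.
- Commercial 5-bromo-2-hydroxy-3-methoxybenzaldehyde (COc1cc(Br)cc(C=O)c1O) is protected with MOMCl/iPr2NEt as 5-bromo-3-methoxy-2-(methoxymethoxy)benzaldehyde F1.
- F1 is coupled with 4 as in step 2 to give the chain-bearing benzaldehyde F2.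
- Van Leusen reductive cyanation (TosMIC, KOtBu, DME; then MeOH, reflux) gives the arylacetonitrile F3, and KOH in aqueous EtOH gives the arylacetic acid F4.
- DCC/DMAP joins F4 to 11 to give the N-acyl oxazolidinone F5.
- The Bu2BOTf aldol with 15, LiBH4 reduction and Ag2O/BnBr, run as in steps 8 to 10, lead through the syn aldol adduct F6 and the 1,3-diol F7 to the primary benzyl ether F8.
- TFA in CH2Cl2 at 0 °C should then ionise the benzylic alcohol. The acetal-protected phenol oxygen should capture the cation on the face away from the C3 substituent with loss of the methoxymethyl group, giving trans 27. Steps 14 to 17 follow from there.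

*Step 11.* Three processes may interfere.
- The hindered secondary alkoxide may add sluggishly to dichloroacetylene.
- Excess base may deprotonate the furfurylic position and expel benzyl oxide.
- The terminal ynol ether may decay during isolation.

The fallback builds the two-carbon unit on oxygen through a carbonyl olefination instead of an addition to a haloalkyne. It sets out from 20 and returns at 22. Formylation (HCO2H, DCC, DMAP, CH2Cl2, 0 °C) gives the formate ester F9. PPh3/CCl4 in THF at 60 °C converts its carbonyl group into the 2,2-dichlorovinyl ether F10. n-BuLi (2.2 equiv, −78 °C) then effects elimination and chlorine–lithium exchange to lithium acetylide 22, which is protonated as in step 11.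

*Step 5.* The oxidant may degrade the electron-rich furan, or the enolisable aldehyde stage may self-condense before it is hydrated and oxidised further. The fallback avoids any oxidation next to the furan. It sets out from aldehyde 5, replaces steps 3 to 5 and returns at 10. Van Leusen reductive cyanation (TosMIC, KOtBu, DME, −30 °C; then MeOH, reflux) gives the furylacetonitrile F11, and hydrolysis with KOH in aqueous EtOH followed by careful acidification gives acid 10.

**Further compounds**
F1 | step 12 | 5-bromo-3-methoxy-2-(methoxymethoxy)benzaldehyde | COCOc1c(OC)cc(Br)cc1C=O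
F2 | step 12 | chain-bearing benzaldehyde: 3-methoxy-2-(methoxymethoxy)-5-[3-(triisopropylsilyloxy)propyl]benzaldehyde | CC(C)[Si](C(C)C)(C(C)C)OCCCc1cc(OC)c(OCOC)c(C=O)c1
F3 | step 12 | arylacetonitrile: {3-methoxy-2-(methoxymethoxy)-5-[3-(triisopropylsilyloxy)propyl]phenyl}acetonitrile | CC(C)[Si](C(C)C)(C(C)C)OCCCc1cc(OC)c(OCOC)c(CC#N)c1
F4 | step 12 | arylacetic acid: {3-methoxy-2-(methoxymethoxy)-5-[3-(triisopropylsilyloxy)propyl]phenyl}acetic acid | CC(C)[Si](C(C)C)(C(C)C)OCCCc1cc(OC)c(OCOC)c(CC(=O)O)c1
F5 | step 12 | N-acyl oxazolidinone: (S)-4-benzyl-3-(arylacetyl)oxazolidin-2-one from F4 | CC(C)[Si](C(C)C)(C(C)C)OCCCc1cc(OC)c(OCOC)c(CC(=O)N2[C@@H](Cc3ccccc3)COC2=O)c1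
F6 | step 12 | syn aldol adduct, (4S) auxiliary, (2S,3S) acyl chain | CC(C)[Si](C(C)C)(C(C)C)OCCCc1cc(OC)c(OCOC)c(c1)[C@H](C(=O)N1[C@@H](Cc2ccccc2)COC1=O)[C@@H](c1cc(OC)c(OCc2ccccc2)c(OC)c1)O
F7 | step 12 | 1,3-diol, (1S,2R) | CC(C)[Si](C(C)C)(C(C)C)OCCCc1cc(OC)c(OCOC)c(c1)[C@H](CO)[C@@H](c1cc(OC)c(OCc2ccccc2)c(OC)c1)O
F8 | step 12 | primary benzyl ether of F7, (1S,2R) | CC(C)[Si](C(C)C)(C(C)C)OCCCc1cc(OC)c(OCOC)c(c1)[C@H](COCc1ccccc1)[C@@H](c1cc(OC)c(OCc2ccccc2)c(OC)c1)O
F9 | step 11 | formate ester of 20 | CC(C)[Si](C(C)C)(C(C)C)OCCCc1coc(c1)[C@H](COCc1ccccc1)[C@@H](c1cc(OC)c(OCc2ccccc2)c(OC)c1)OC=O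
F10 | step 11 | 2,2-dichlorovinyl ether of 20 | CC(C)[Si](C(C)C)(C(C)C)OCCCc1coc(c1)[C@H](COCc1ccccc1)[C@@H](c1cc(OC)c(OCc2ccccc2)c(OC)c1)OC=C(Cl)Cl
F11 | step 5 | furylacetonitrile: {4-[3-(triisopropylsilyloxy)propyl]furan-2-yl}acetonitrile | CC(C)[Si](C(C)C)(C(C)C)OCCCc1coc(CC#N)c1
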